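**Retrosynthetic overview**
1. Target 38 ← desilylation ← methyl addition to C4 ketone of the trans-fused hydroazulenone 36 (tertiary carbinol set last, on the bicycle).
2. Seven-membered ring ← intramolecular Nozaki–Hiyama–Kishi closure (C9–C10) of iodoalkene aldehyde 34.
3. 34 ← late aldol union (C5–C6) of cyclopentenone fragment 29 (C1–C5, C10, C18) with aldehyde fragment 20 (C6–C9, C11–C17, side-chain stereocentres and acetates already in place).
4. 20 ← organocatalytic Mukaiyama–Michael (C7–C11) of enal 3 with ketene thioacetal 7, then alkoxyallylboration (C12–C13) and cross-metathesis (isobutenyl); 29 ← (S)-4-hydroxycyclopentenone 21.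
5. Ring order: the five-membered ring is carried from 21; the seven-membered ring is closed three steps from the end.

Assumption: positions are numbered C1/C5 ring fusion, C4 methyl carbinol, C6 and C9 carbinols, C10 methylidene carbon, C7 bearing the C11–C15 side chain; 21 and 23 are taken as commercially available.

**Route**

Step 1
Reactants: 1 (Z)-but-2-ene-1,4-diol
Product: 2 (Z)-4-{[tert-butyl(diphenyl)silyl]oxy}but-2-en-1-ol
Conditions: NaH (1.0 equiv), THF, 0 °C; tBuPh2SiCl, 0 °C → rt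
Reagents that add atoms: tert-butyl(chloro)diphenylsilane CC(C)(C)[Si](Cl)(c1ccccc1)c1ccccc1
Why: O-silylation of the monosodium alkoxide of a symmetric diol gives the mono-ether selectively; no stereocentre is formed.

Step 2
Reactants: 2 (Z)-4-{[tert-butyl(diphenyl)silyl]oxy}but-2-en-1-ol
Product: 3 (E)-4-{[tert-butyl(diphenyl)silyl]oxy}but-2-enal
Conditions: [C5H5NH][CrO3Cl] (pyridinium chlorochromate), NaOAc, CH2Cl2, rt
Reagents that add atoms: none
Why: Chlorochromate oxidation of the allylic alcohol gives the enal, which isomerises under the conditions to the conjugated (E)-isomer.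

Step 3
Reactants: 4 propanoyl chloride
Product: 5 S-propan-2-yl propanethioate
Conditions: iPrSH, pyridine, CH2Cl2, 0 °C
Reagents that add atoms: propane-2-thiol CC(C)S
Why: Nucleophilic acyl substitution by the thiol gives the thioester needed for a geometrically defined ketene thioacetal.

Step 4
Reactants: 5 S-propan-2-yl propanethioate
Product: 7 (Z)-trimethyl{[1-(propan-2-ylsulfanyl)prop-1-en-1-yl]oxy}silane, via lithium enolate 6 (not isolated)
Conditions: LiN(iPr)2 (LDA), THF, −78 °C; Me3SiCl, −78 °C → rt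
Reagents that add atoms: chlorotrimethylsilane C[Si](C)(C)Cl
Why: Kinetic enolisation in THF places the methyl group trans to O–Li, and O-silylation (silyl ketene acetal formation) fixes the (Z)-ketene thioacetal.

Step 5
Reactants: 3 (E)-4-{[tert-butyl(diphenyl)silyl]oxy}but-2-enal; 7 (Z)-trimethyl{[1-(propan-2-ylsulfanyl)prop-1-en-1-yl]oxy}silane
Product: 9 S-propan-2-yl (2R,3S)-3-({[tert-butyl(diphenyl)silyl]oxy}methyl)-5,5-dimethoxy-2-methylpentanethioate, via oxo thioester 8 (not isolated)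
Conditions: (2R,5R)-5-benzyl-2-tert-butyl-3-methylimidazolidin-4-one·CCl3CO2H (20 mol %), CH2Cl2/H2O, −78 → −55 °C; then HC(OMe)3, MeOH, PPTS (cat.), 0 °C → rt
Reagents that add atoms: trimethyl orthoformate COC(OC)OC
Why: Organocatalytic Mukaiyama–Michael addition in which the (2R,5R)-imidazolidinone iminium ion shields one face of the enal and so sets C7, while the open transition state of the (Z)-ketene thioacetal is expected to give the 2,3-syn relationship that sets C11; acetalisation in the same flask masks the C9 aldehyde.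

Step 6
Reactants: 9 S-propan-2-yl (2R,3S)-3-({[tert-butyl(diphenyl)silyl]oxy}methyl)-5,5-dimethoxy-2-methylpentanethioate
Product: 10 (2R,3S)-3-({[tert-butyl(diphenyl)silyl]oxy}methyl)-5,5-dimethoxy-2-methylpentanal
Conditions: iBu2AlH (1.1 equiv), CH2Cl2, −78 °C; Rochelle salt work-up
Reagents that add atoms: none
Why: Partial reduction of the thioester stops at the aldehyde because the tetrahedral aluminium hemithioacetal is stable at −78 °C; the α-stereocentre is not touched under these non-basic conditions.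

Step 7
Reactants: 11 prop-2-en-1-ol
Product: 12 1-methoxy-4-[(prop-2-en-1-yloxy)methyl]benzene
Conditions: NaH, 4-methoxybenzyl chloride, Bu4NI (cat.), THF/DMF, 0 °C → rt
Reagents that add atoms: 4-methoxybenzyl chloride COc1ccc(CCl)cc1
Why: Williamson etherification gives the allyl ether that serves as the C13–C14 unit.

Step 8
Reactants: 10 (2R,3S)-3-({[tert-butyl(diphenyl)silyl]oxy}methyl)-5,5-dimethoxy-2-methylpentanal; 12 1-methoxy-4-[(prop-2-en-1-yloxy)methyl]benzene
Product: 14 (3S,4S,5R,6S)-6-({[tert-butyl(diphenyl)silyl]oxy}methyl)-8,8-dimethoxy-3-[(4-methoxyphenyl)methoxy]-5-methyloct-1-en-4-ol, via allylborane 13 (not isolated)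
Conditions: 12, sec-BuLi, THF, −78 °C; (+)-Ipc2BOMe; BF3·OEt2; then 10, −78 °C; NaOH, H2O2, 0 °C → rt
Reagents that add atoms: none
Why: Brown alkoxyallylboration through a chair Zimmerman–Traxler transition state, in which the (Z)-γ-alkoxyallylborane gives the syn-diol relationship and the isopinocampheyl groups derived from (+)-Ipc2BOMe select the aldehyde face, setting C12 (S) and C13 (S) under reagent control.

Step 9
Reactants: 14 (3S,4S,5R,6S)-6-({[tert-butyl(diphenyl)silyl]oxy}methyl)-8,8-dimethoxy-3-[(4-methoxyphenyl)methoxy]-5-methyloct-1-en-4-ol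
Product: 15 (3S,4S,5R,6S)-6-({[tert-butyl(diphenyl)silyl]oxy}methyl)-8,8-dimethoxy-5-methyloct-1-ene-3,4-diol
Conditions: DDQ, CH2Cl2/pH 7 buffer (10:1), 0 °C
Reagents that add atoms: none
Why: Oxidative cleavage of the 4-methoxybenzyl ether under neutral, wet conditions frees the diol without disturbing the acid-labile dimethyl acetal.

Step 10
Reactants: 15 (3S,4S,5R,6S)-6-({[tert-butyl(diphenyl)silyl]oxy}methyl)-8,8-dimethoxy-5-methyloct-1-ene-3,4-diol
Product: 16 (3S,4S,5R,6S)-6-({[tert-butyl(diphenyl)silyl]oxy}methyl)-8,8-dimethoxy-5-methyloct-1-ene-3,4-diyl diacetate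
Conditions: Ac2O, pyridine, DMAP (cat.), CH2Cl2, rt
Reagents that add atoms: acetic anhydride CC(=O)OC(C)=O
Why: Acylation of both secondary alcohols installs the two acetates of the target with retention at C12 and C13.

Step 11
Reactants: 16 (3S,4S,5R,6S)-6-({[tert-butyl(diphenyl)silyl]oxy}methyl)-8,8-dimethoxy-5-methyloct-1-ene-3,4-diyl diacetate; 17 2-methylbut-2-ene
Product: 18 (4S,5S,6R,7S)-7-({[tert-butyl(diphenyl)silyl]oxy}methyl)-9,9-dimethoxy-2,6-dimethylnon-2-ene-4,5-diyl diacetate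
Conditions: second-generation Grubbs catalyst RuCl2(=CHPh)(H2IMes)(PCy3) (5 mol %), 17/CH2Cl2 (1:1), 40 °C, sealed tube
Reagents that add atoms: none
Why: Olefin cross-metathesis with excess 2-methylbut-2-ene converts the terminal vinyl group into the 2-methylprop-1-enyl group, with no E/Z issue.

Step 12
Reactants: 18 (4S,5S,6R,7S)-7-({[tert-butyl(diphenyl)silyl]oxy}methyl)-9,9-dimethoxy-2,6-dimethylnon-2-ene-4,5-diyl diacetate
Product: 19 (4S,5S,6R,7S)-7-(hydroxymethyl)-9,9-dimethoxy-2,6-dimethylnon-2-ene-4,5-diyl diacetate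
Conditions: Bu4NF, AcOH (1:1), THF, 0 °C → rt
Reagents that add atoms: none
Why: Buffered fluoride desilylation frees the primary alcohol while the acetates and the acetal survive.

Step 13
Reactants: 19 (4S,5S,6R,7S)-7-(hydroxymethyl)-9,9-dimethoxy-2,6-dimethylnon-2-ene-4,5-diyl diacetate
Product: 20 (2S,3R,4S,5S)-4,5-bis(acetyloxy)-2-(2,2-dimethoxyethyl)-3,7-dimethyloct-6-enal
Conditions: Dess–Martin periodinane, NaHCO3, CH2Cl2, 0 °C → rt
Reagents that add atoms: none
Why: Dess–Martin oxidation under buffered conditions gives the α-branched aldehyde without epimerising C7.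

Step 14
Reactants: 21 (S)-4-hydroxycyclopent-2-en-1-one
Product: 22 (S)-4-{[tert-butyl(dimethyl)silyl]oxy}cyclopent-2-en-1-one
Conditions: tBuMe2SiCl, imidazole, DMF, 0 °C → rt
Reagents that add atoms: tert-butyl(chloro)dimethylsilane CC(C)(C)[Si](C)(C)Cl
Why: Silylation protects the carbinol, which then directs the conjugate addition.

Step 15
Reactants: 22 (S)-4-{[tert-butyl(dimethyl)silyl]oxy}cyclopent-2-en-1-one; 23 (1-bromoethenyl)trimethylsilane
Product: 25 (3S,4S)-4-{[tert-butyl(dimethyl)silyl]oxy}-3-[1-(trimethylsilyl)ethenyl]cyclopentan-1-one, via Grignard reagent 24 (not isolated)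
Conditions: 23, Mg, THF; CuI (10 mol %), THF, −78 → −40 °C; then 22; aq. NH4Cl
Reagents that add atoms: none
Why: Copper-catalysed conjugate addition of the alkenyl Grignard reagent occurs trans to the silyloxy group and so sets C1.

Step 16
Reactants: 25 (3S,4S)-4-{[tert-butyl(dimethyl)silyl]oxy}-3-[1-(trimethylsilyl)ethenyl]cyclopentan-1-one
Product: 26 (3S,4S)-4-{[tert-butyl(dimethyl)silyl]oxy}-3-(1-iodoethenyl)cyclopentan-1-one
Conditions: N-iodosuccinimide, MeCN/ClCH2CN (3:1), 0 °C → rt, dark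
Reagents that add atoms: N-iodosuccinimide O=C1CCC(=O)N1I
Why: Iododesilylation (ipso substitution of the vinylsilane) gives the 1-iodoalkene needed for the later chromium-mediated ring closure, before any electron-rich alkene is present.

Step 17
Reactants: 26 (3S,4S)-4-{[tert-butyl(dimethyl)silyl]oxy}-3-(1-iodoethenyl)cyclopentan-1-one
Product: 27 (3S,4S)-4-hydroxy-3-(1-iodoethenyl)cyclopentan-1-one
Conditions: aq. HF (48 %), MeCN, 0 °C
Reagents that add atoms: none
Why: Acidic desilylation unmasks the β-hydroxy ketone without base-induced isomerisation.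

Step 18
Reactants: 27 (3S,4S)-4-hydroxy-3-(1-iodoethenyl)cyclopentan-1-one
Product: 29 (S)-4-(1-iodoethenyl)cyclopent-2-en-1-one, via mesylate 28 (not isolated)
Conditions: MsCl, Et3N, CH2Cl2, 0 °C
Reagents that add atoms: none
Why: Mesylation followed by E1cB elimination of the β-sulfonate gives the enone and removes the temporary stereocentre while C1 stays intact.

Step 19
Reactants: 29 (S)-4-(1-iodoethenyl)cyclopent-2-en-1-one; 20 (2S,3R,4S,5S)-4,5-bis(acetyloxy)-2-(2,2-dimethoxyethyl)-3,7-dimethyloct-6-enal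
Product: 31 (4S,5S,6R,7S)-7-{(R)-hydroxy[(1R,5R)-5-(1-iodoethenyl)-2-oxocyclopent-3-en-1-yl]methyl}-9,9-dimethoxy-2,6-dimethylnon-2-ene-4,5-diyl diacetate, via lithium dienolate 30 (not isolated)
Conditions: LiN(iPr)2 (1.05 equiv), THF, −78 °C, 30 min; then 20, −78 °C, 1 h; AcOH quench at −78 °C
Reagents that add atoms: none
Why: Aldol addition of the kinetic cross-conjugated lithium dienolate, in which the aldehyde approaches trans to the C1 substituent (sets C5), the cyclic (E)-enolate reacts through a Zimmerman–Traxler chair to give the anti aldol, and Felkin–Anh attack on the α-branched aldehyde reinforces it (sets C6).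

Step 20
Reactants: 31 (4S,5S,6R,7S)-7-{(R)-hydroxy[(1R,5R)-5-(1-iodoethenyl)-2-oxocyclopent-3-en-1-yl]methyl}-9,9-dimethoxy-2,6-dimethylnon-2-ene-4,5-diyl diacetate
Product: 34 (4S,5S,6R,7S)-7-{(R)-[(1R,5R)-5-(1-iodoethenyl)-2-oxocyclopent-3-en-1-yl](triethylsilyloxy)methyl}-2,6-dimethyl-9-oxonon-2-ene-4,5-diyl diacetate, via silyl ether acetal 32 (not isolated), via pyridinium salt 33 (not isolated)
Conditions: Et3SiOTf (3 equiv), 2,6-lutidine (5 equiv), CH2Cl2, −78 → 0 °C; then H2O, 0 °C → rt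
Reagents that add atoms: triethylsilyl trifluoromethanesulfonate CC[Si](CC)(CC)OS(=O)(=O)C(F)(F)F; water O
Why: O-silylation protects the aldol hydroxyl against retro-aldol cleavage, and the same silyl triflate/lutidine pair converts the dimethyl acetal into a pyridinium N,O-acetal that water hydrolyses to the C9 aldehyde under non-acidic conditions.

Step 21
Reactants: 34 (4S,5S,6R,7S)-7-{(R)-[(1R,5R)-5-(1-iodoethenyl)-2-oxocyclopent-3-en-1-yl](triethylsilyloxy)methyl}-2,6-dimethyl-9-oxonon-2-ene-4,5-diyl diacetate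
Product: 36 (2R,3S,4S)-2-[(3aR,4R,5S,7R,8aR)-7-hydroxy-8-methylidene-3-oxo-4-(triethylsilyloxy)-3,3a,4,5,6,7,8,8a-octahydroazulen-5-yl]-6-methylhept-5-ene-3,4-diyl diacetate, via alkenylchromium species 35 (not isolated)
Conditions: CrCl2 (8 equiv), NiCl2 (2 mol %), DMF/THF (3:1), rt, 0.003 M
Reagents that add atoms: none
Why: Intramolecular Nozaki–Hiyama–Kishi reaction, in which zerovalent nickel inserts into the carbon–iodine bond, the alkenyl group passes to trivalent chromium and adds only to the aldehyde (enone and acetates are inert), closing the seven-membered ring; the C9 carbinol is expected to form with oxygen pseudo-axial to avoid allylic strain with the methylidene group, giving mainly the 9R epimer.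

Step 22
Reactants: 36 (2R,3S,4S)-2-[(3aR,4R,5S,7R,8aR)-7-hydroxy-8-methylidene-3-oxo-4-(triethylsilyloxy)-3,3a,4,5,6,7,8,8a-octahydroazulen-5-yl]-6-methylhept-5-ene-3,4-diyl diacetate
Product: 37 (2R,3S,4S)-2-[(3S,3aR,4R,5S,7R,8aR)-3,7-dihydroxy-3-methyl-8-methylidene-4-(triethylsilyloxy)-3,3a,4,5,6,7,8,8a-octahydroazulen-5-yl]-6-methylhept-5-ene-3,4-diyl diacetate
Conditions: MeLi (3.5 equiv), CeCl3 (4 equiv, dried), THF, −78 °C; aq. NH4Cl
Reagents that add atoms: methyllithium [Li]C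
Why: Organocerium 1,2-addition to the enone, which at −78 °C is faster than attack on the acetates; the methyl group should enter from the face opposite the pseudo-axial C5–H and away from the gauche C6 silyloxy group, placing the C4 hydroxyl syn to the C6 oxygen (4S).

Step 23
Reactants: 37 (2R,3S,4S)-2-[(3S,3aR,4R,5S,7R,8aR)-3,7-dihydroxy-3-methyl-8-methylidene-4-(triethylsilyloxy)-3,3a,4,5,6,7,8,8a-octahydroazulen-5-yl]-6-methylhept-5-ene-3,4-diyl diacetate
Product: 38 (2R,3S,4S)-2-[(3S,3aR,4R,5S,7R,8aR)-3,4,7-trihydroxy-3-methyl-8-methylidene-3,3a,4,5,6,7,8,8a-octahydroazulen-5-yl]-6-methylhept-5-ene-3,4-diyl diacetate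
Conditions: HF·pyridine, pyridine, THF, 0 °C → rt
Reagents that add atoms: none
Why: Buffered fluoride desilylation removes the triethylsilyl ether without acyl migration or ionisation of the tertiary allylic alcohol, giving the target.

**Compound list**
1 | (Z)-but-2-ene-1,4-diol | OC/C=C\CO | starting material
2 | (Z)-4-{[tert-butyl(diphenyl)silyl]oxy}but-2-en-1-ol | OC/C=C\CO[Si](c1ccccc1)(c1ccccc1)C(C)(C)C | intermediate
3 | (E)-4-{[tert-butyl(diphenyl)silyl]oxy}but-2-enal | O=C/C=C/CO[Si](c1ccccc1)(c1ccccc1)C(C)(C)C | intermediate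
4 | propanoyl chloride | CCC(=O)Cl | starting material
5 | S-propan-2-yl propanethioate | CCC(=O)SC(C)C | intermediate
6 | lithium (Z)-1-(propan-2-ylsulfanyl)prop-1-en-1-olate | C/C=C(/O[Li])SC(C)C | intermediate
7 | (Z)-trimethyl{[1-(propan-2-ylsulfanyl)prop-1-en-1-yl]oxy}silane | C/C=C(/O[Si](C)(C)C)SC(C)C | intermediate
8 | S-propan-2-yl (2R,3S)-3-({[tert-butyl(diphenyl)silyl]oxy}methyl)-2-methyl-5-oxopentanethioate | O=CC[C@H](CO[Si](c1ccccc1)(c1ccccc1)C(C)(C)C)[C@@H](C)C(=O)SC(C)C | intermediate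
9 | S-propan-2-yl (2R,3S)-3-({[tert-butyl(diphenyl)silyl]oxy}methyl)-5,5-dimethoxy-2-methylpentanethioate | COC(OC)C[C@H](CO[Si](c1ccccc1)(c1ccccc1)C(C)(C)C)[C@@H](C)C(=O)SC(C)C | intermediate
10 | (2R,3S)-3-({[tert-butyl(diphenyl)silyl]oxy}methyl)-5,5-dimethoxy-2-methylpentanal | COC(OC)C[C@H](CO[Si](c1ccccc1)(c1ccccc1)C(C)(C)C)[C@@H](C)C=O | intermediate
11 | prop-2-en-1-ol | C=CCO | starting material
12 | 1-methoxy-4-[(prop-2-en-1-yloxy)methyl]benzene | C=CCOCc1ccc(OC)cc1 | intermediate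
13 | [(Z)-3-(4-methoxybenzyloxy)prop-2-en-1-yl]bis(isopinocampheyl)borane, isopinocampheyl groups from (−)-α-pinene | COc1ccc(CO/C=C\CB([C@H]2C[C@H]3C[C@@H]([C@@H]2C)C3(C)C)[C@H]2C[C@H]3C[C@@H]([C@@H]2C)C3(C)C)cc1 | intermediate
14 | (3S,4S,5R,6S)-6-({[tert-butyl(diphenyl)silyl]oxy}methyl)-8,8-dimethoxy-3-[(4-methoxyphenyl)methoxy]-5-methyloct-1-en-4-ol | COC(OC)C[C@H](CO[Si](c1ccccc1)(c1ccccc1)C(C)(C)C)[C@@H](C)[C@H](O)[C@H](C=C)OCc1ccc(OC)cc1 | intermediate
15 | (3S,4S,5R,6S)-6-({[tert-butyl(diphenyl)silyl]oxy}methyl)-8,8-dimethoxy-5-methyloct-1-ene-3,4-diol | COC(OC)C[C@H](CO[Si](c1ccccc1)(c1ccccc1)C(C)(C)C)[C@@H](C)[C@H](O)[C@H](C=C)O | intermediate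
16 | (3S,4S,5R,6S)-6-({[tert-butyl(diphenyl)silyl]oxy}methyl)-8,8-dimethoxy-5-methyloct-1-ene-3,4-diyl diacetate | COC(OC)C[C@H](CO[Si](c1ccccc1)(c1ccccc1)C(C)(C)C)[C@@H](C)[C@H](OC(C)=O)[C@H](C=C)OC(C)=O | intermediate
17 | 2-methylbut-2-ene | CC=C(C)C | starting material
18 | (4S,5S,6R,7S)-7-({[tert-butyl(diphenyl)silyl]oxy}methyl)-9,9-dimethoxy-2,6-dimethylnon-2-ene-4,5-diyl diacetate | COC(OC)C[C@H](CO[Si](c1ccccc1)(c1ccccc1)C(C)(C)C)[C@@H](C)[C@H](OC(C)=O)[C@H](C=C(C)C)OC(C)=O | intermediate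
19 | (4S,5S,6R,7S)-7-(hydroxymethyl)-9,9-dimethoxy-2,6-dimethylnon-2-ene-4,5-diyl diacetate | COC(OC)C[C@H](CO)[C@@H](C)[C@H](OC(C)=O)[C@H](C=C(C)C)OC(C)=O | intermediate
20 | (2S,3R,4S,5S)-4,5-bis(acetyloxy)-2-(2,2-dimethoxyethyl)-3,7-dimethyloct-6-enal | COC(OC)C[C@H](C=O)[C@@H](C)[C@H](OC(C)=O)[C@H](C=C(C)C)OC(C)=O | intermediate
21 | (S)-4-hydroxycyclopent-2-en-1-one | O=C1C=C[C@@H](O)C1 | starting material
22 | (S)-4-{[tert-butyl(dimethyl)silyl]oxy}cyclopent-2-en-1-one | O=C1C=C[C@@H](O[Si](C)(C)C(C)(C)C)C1 | intermediate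
23 | (1-bromoethenyl)trimethylsilane | C=C(Br)[Si](C)(C)C | starting material
24 | [1-(trimethylsilyl)ethenyl]magnesium bromide | C=C([Mg]Br)[Si](C)(C)C | intermediate
25 | (3S,4S)-4-{[tert-butyl(dimethyl)silyl]oxy}-3-[1-(trimethylsilyl)ethenyl]cyclopentan-1-one | O=C1C[C@H](O[Si](C)(C)C(C)(C)C)[C@@H](C(=C)[Si](C)(C)C)C1 | intermediate
26 | (3S,4S)-4-{[tert-butyl(dimethyl)silyl]oxy}-3-(1-iodoethenyl)cyclopentan-1-one | O=C1C[C@H](O[Si](C)(C)C(C)(C)C)[C@@H](C(I)=C)C1 | intermediate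
27 | (3S,4S)-4-hydroxy-3-(1-iodoethenyl)cyclopentan-1-one | O=C1C[C@H](O)[C@@H](C(I)=C)C1 | intermediate
28 | (1S,2S)-2-(1-iodoethenyl)-4-oxocyclopentyl methanesulfonate | O=C1C[C@H](OS(C)(=O)=O)[C@@H](C(I)=C)C1 | intermediate
29 | (S)-4-(1-iodoethenyl)cyclopent-2-en-1-one | O=C1C=C[C@@H](C(I)=C)C1 | intermediate
30 | lithium (R)-3-(1-iodoethenyl)cyclopenta-1,4-dien-1-olate | [Li]OC1=C[C@H](C(I)=C)C=C1 | intermediate
31 | (4S,5S,6R,7S)-7-{(R)-hydroxy[(1R,5R)-5-(1-iodoethenyl)-2-oxocyclopent-3-en-1-yl]methyl}-9,9-dimethoxy-2,6-dimethylnon-2-ene-4,5-diyl diacetate | COC(OC)C[C@@H]([C@@H](C)[C@H](OC(C)=O)[C@H](C=C(C)C)OC(C)=O)[C@@H](O)[C@H]1[C@H](C(I)=C)C=CC1=O | intermediate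
32 | triethylsilyl ether of 31 (silyloxy in place of the carbinol OH, dimethyl acetal intact) | COC(OC)C[C@@H]([C@@H](C)[C@H](OC(C)=O)[C@H](C=C(C)C)OC(C)=O)[C@@H](O[Si](CC)(CC)CC)[C@H]1[C@H](C(I)=C)C=CC1=O | intermediate
33 | 2,6-dimethylpyridinium N,O-acetal triflate of 32 (C9 carries one OMe and the pyridinium nitrogen) | COC(C[C@@H]([C@@H](C)[C@H](OC(C)=O)[C@H](C=C(C)C)OC(C)=O)[C@@H](O[Si](CC)(CC)CC)[C@H]1[C@H](C(I)=C)C=CC1=O)[n+]1c(C)cccc1C.[O-]S(=O)(=O)C(F)(F)F | intermediate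
34 | (4S,5S,6R,7S)-7-{(R)-[(1R,5R)-5-(1-iodoethenyl)-2-oxocyclopent-3-en-1-yl](triethylsilyloxy)methyl}-2,6-dimethyl-9-oxonon-2-ene-4,5-diyl diacetate | O=CC[C@@H]([C@@H](C)[C@H](OC(C)=O)[C@H](C=C(C)C)OC(C)=O)[C@@H](O[Si](CC)(CC)CC)[C@H]1[C@H](C(I)=C)C=CC1=O | intermediate
35 | dichlorochromium alkenyl species of 34 (CrCl2 in place of iodine) | O=CC[C@@H]([C@@H](C)[C@H](OC(C)=O)[C@H](C=C(C)C)OC(C)=O)[C@@H](O[Si](CC)(CC)CC)[C@H]1[C@H](C(=C)[Cr](Cl)Cl)C=CC1=O | intermediate
36 | (2R,3S,4S)-2-[(3aR,4R,5S,7R,8aR)-7-hydroxy-8-methylidene-3-oxo-4-(triethylsilyloxy)-3,3a,4,5,6,7,8,8a-octahydroazulen-5-yl]-6-methylhept-5-ene-3,4-diyl diacetate | C=C1[C@H](O)C[C@@H]([C@@H](C)[C@H](OC(C)=O)[C@H](C=C(C)C)OC(C)=O)[C@@H](O[Si](CC)(CC)CC)[C@H]2[C@H]1C=CC2=O | intermediate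
37 | (2R,3S,4S)-2-[(3S,3aR,4R,5S,7R,8aR)-3,7-dihydroxy-3-methyl-8-methylidene-4-(triethylsilyloxy)-3,3a,4,5,6,7,8,8a-octahydroazulen-5-yl]-6-methylhept-5-ene-3,4-diyl diacetate | C=C1[C@H](O)C[C@@H]([C@@H](C)[C@H](OC(C)=O)[C@H](C=C(C)C)OC(C)=O)[C@@H](O[Si](CC)(CC)CC)[C@H]2[C@H]1C=C[C@]2(C)O | intermediate
38 | (2R,3S,4S)-2-[(3S,3aR,4R,5S,7R,8aR)-3,4,7-trihydroxy-3-methyl-8-methylidene-3,3a,4,5,6,7,8,8a-octahydroazulen-5-yl]-6-methylhept-5-ene-3,4-diyl diacetate | C=C1[C@H](O)C[C@@H]([C@@H](C)[C@H](OC(C)=O)[C@H](C=C(C)C)OC(C)=O)[C@@H](O)[C@H]2[C@H]1C=C[C@]2(C)O | target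

**Totals**
Total step count: 23.
Longest linear sequence: 15 steps (1, 2, 5, 6, 8, 9, 10, 11, 12, 13, 19, 20, 21, 22, 23).

**Steps most likely to fail**

Step 5 (Mukaiyama–Michael: syn/anti ratio and enantioselectivity with the γ-silyloxy enal). The fallback sets out from 2 and 4 and comes back at 8. Acylation of 2 with 4 (pyridine) gives (Z)-4-{[tert-butyl(diphenyl)silyl]oxy}but-2-en-1-yl propanoate F1. An enantioselective boron-enolate Ireland–Claisen rearrangement follows (Corey's chiral 1,2-diphenylethylenediamine bis-sulfonamide bromoborane, Et3N, toluene/hexane, −78 → 4 °C); the E(O)-enolate and the (Z)-alkene both sit pseudo-axial in the chair, which gives the 2,3-syn acid (2R,3S)-3-({[tert-butyl(diphenyl)silyl]oxy}methyl)-2-methylpent-4-enoic acid F2, with the controller enantiomer chosen for this sense. Thioesterification (iPrSH, DCC, DMAP) gives S-propan-2-yl (2R,3S)-3-({[tert-butyl(diphenyl)silyl]oxy}methyl)-2-methylpent-4-enethioate F3. Hydroboration of the vinyl group (9-BBN, then NaBO3) gives S-propan-2-yl (2R,3S)-3-({[tert-butyl(diphenyl)silyl]oxy}methyl)-5-hydroxy-2-methylpentanethioate F4. Dess–Martin oxidation then gives 8, which is acetalised to 9 as in step 5.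

Step 21 (seven-membered ring closure and C9 configuration). The fallback sets out from 34 and comes back at 37, replacing substrate control at C9 by reagent control. The cyclisation is run as before and the product is taken on as the C9-epimeric mixture of 36 F5. Methylcerium addition as in step 22 gives the C9-epimeric mixture of 37 F6. MnO2 (CH2Cl2, rt) oxidises only the secondary allylic alcohol and gives the 9-oxo derivative of 37 F7, an α-methylidene ketone. Reduction with (S)-2-methyl-CBS-oxazaborolidine and catecholborane (toluene, −78 °C) treats the alkenyl side as the large group and delivers the 9R alcohol 37.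

Step 22 (facial selectivity at C4 and competition from the acetates). The fallback sets out from 36 and comes back at 38; it applies if methyl adds from the wrong face, and turns that same facial preference to advantage by delivering oxygen instead of carbon to C4. Silylation of 36 (Et3SiCl, imidazole) gives the 7-O-triethylsilyl ether of 36 F8. Methylcerium addition then gives the C4-epimeric tertiary alcohol F9. Babler–Dauben oxidative transposition with [C5H5NH][CrO3Cl] gives the transposed enone F10 (C2 ketone, C3=C4 bearing the methyl group). Nucleophilic epoxidation (tBuOOH, DBU) from the face that the methyl group had used gives the epoxy ketone F11 with oxygen on the required face of C4. Wharton rearrangement (N2H4·H2O, AcOH, MeOH) gives the bis(triethylsilyl) ether of 38 F12, with the C2=C3 alkene and the 4S carbinol. HF·pyridine then gives 38.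

**Further compounds**
F1 | step 5 | (Z)-4-{[tert-butyl(diphenyl)silyl]oxy}but-2-en-1-yl propanoate | CCC(=O)OC/C=C\CO[Si](c1ccccc1)(c1ccccc1)C(C)(C)C
F2 | step 5 | (2R,3S)-3-({[tert-butyl(diphenyl)silyl]oxy}methyl)-2-methylpent-4-enoic acid | C=C[C@H](CO[Si](c1ccccc1)(c1ccccc1)C(C)(C)C)[C@@H](C)C(=O)O
F3 | step 5 | S-propan-2-yl (2R,3S)-3-({[tert-butyl(diphenyl)silyl]oxy}methyl)-2-methylpent-4-enethioate | C=C[C@H](CO[Si](c1ccccc1)(c1ccccc1)C(C)(C)C)[C@@H](C)C(=O)SC(C)C
F4 | step 5 | S-propan-2-yl (2R,3S)-3-({[tert-butyl(diphenyl)silyl]oxy}methyl)-5-hydroxy-2-methylpentanethioate | OCC[C@H](CO[Si](c1ccccc1)(c1ccccc1)C(C)(C)C)[C@@H](C)C(=O)SC(C)C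
F5 | step 21 | C9-epimeric mixture of 36 | C=C1C(O)C[C@@H]([C@@H](C)[C@H](OC(C)=O)[C@H](C=C(C)C)OC(C)=O)[C@@H](O[Si](CC)(CC)CC)[C@H]2[C@H]1C=CC2=O
F6 | step 21 | C9-epimeric mixture of 37 | C=C1C(O)C[C@@H]([C@@H](C)[C@H](OC(C)=O)[C@H](C=C(C)C)OC(C)=O)[C@@H](O[Si](CC)(CC)CC)[C@H]2[C@H]1C=C[C@]2(C)O
F7 | step 21 | 9-oxo derivative of 37 | C=C1C(=O)C[C@@H]([C@@H](C)[C@H](OC(C)=O)[C@H](C=C(C)C)OC(C)=O)[C@@H](O[Si](CC)(CC)CC)[C@H]2[C@H]1C=C[C@]2(C)O
F8 | step 22 | 7-O-triethylsilyl ether of 36 | C=C1[C@H](O[Si](CC)(CC)CC)C[C@@H]([C@@H](C)[C@H](OC(C)=O)[C@H](C=C(C)C)OC(C)=O)[C@@H](O[Si](CC)(CC)CC)[C@H]2[C@H]1C=CC2=O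
F9 | step 22 | C4-epimeric tertiary alcohol (bis-silyl ether) | C=C1[C@H](O[Si](CC)(CC)CC)C[C@@H]([C@@H](C)[C@H](OC(C)=O)[C@H](C=C(C)C)OC(C)=O)[C@@H](O[Si](CC)(CC)CC)[C@H]2[C@H]1C=C[C@@]2(C)O
F10 | step 22 | transposed enone (C2 ketone, C3=C4 methyl alkene) | C=C1[C@H](O[Si](CC)(CC)CC)C[C@@H]([C@@H](C)[C@H](OC(C)=O)[C@H](C=C(C)C)OC(C)=O)[C@@H](O[Si](CC)(CC)CC)[C@H]2[C@H]1C(=O)C=C2C
F11 | step 22 | epoxy ketone (C3–C4 epoxide) | C=C1[C@H](O[Si](CC)(CC)CC)C[C@@H]([C@@H](C)[C@H](OC(C)=O)[C@H](C=C(C)C)OC(C)=O)[C@@H](O[Si](CC)(CC)CC)[C@H]2[C@H]1C(=O)[C@@H]3O[C@]23C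
F12 | step 22 | bis(triethylsilyl) ether of 38 | C=C1[C@H](O[Si](CC)(CC)CC)C[C@@H]([C@@H](C)[C@H](OC(C)=O)[C@H](C=C(C)C)OC(C)=O)[C@@H](O[Si](CC)(CC)CC)[C@H]2[C@H]1C=C[C@]2(C)O
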